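The dioxane is taken apart into two molecules of the 6α,7α-epoxide of ferruginol methyl ether, so the route rests on how ring B (C5–C6–C7–C8–C9–C10, abietane numbering) is made. The aryl group is first attached to C10 through C8, the ring-C carbon para to the C12 methoxy group. In the key step this methoxy-activated ipso carbon attacks a C7 triflate to close a five-membered spiro ring (C5, C6, C7, C8, C10); a 1,2-shift of C10 from C8 to C9 then expands it to six-membered ring B and restores aromatic ring C. The precursor is a monocyclic 2-(2-arylcyclohexyl)ethanol made by asymmetric conjugate addition.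

Key step: step 4

Remark: atoms carry abietane numbers throughout, also in the monocyclic precursors. (S)-BINAP is assumed to give the 3S adduct, by analogy with [RhCl(cod)]2/BINAP-catalysed aryl additions to cyclohex-2-enone; otherwise its antipode is used.

Step 1
Reactants: 1 3-methylcyclohex-2-en-1-one; 2 4-bromo-1-methoxy-2-(propan-2-yl)benzene
Product: 6 (2R,3S)-3-[4-methoxy-3-(propan-2-yl)phenyl]-3-methyl-2-(prop-2-en-1-yl)cyclohexan-1-one, via aryllithium 3 (not isolated), via arylalane 4 (not isolated), via aluminium enolate 5 (not isolated)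
Conditions: 2, n-BuLi, Et2O, −78 °C; Me2AlCl; then 1, [RhCl(cod)]2 (cat.), (S)-BINAP, THF, 40 °C; then MeLi, HMPA, allyl iodide, −40 °C to rt
Reagents that add atoms: allyl iodide (C=CCI)
Why: The [RhCl(cod)]2/BINAP-catalysed asymmetric 1,4-addition of the aryl alane to the β-methyl enone should set the quaternary C10 centre under ligand control, and the regiodefined aluminium enolate, activated as its ate complex, should be C-allylated at C5 anti to the pseudoaxial aryl group, which gives the trans aryl/allyl relation (tandem conjugate addition–enolate alkylation).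

Step 2
Reactants: 6 (2R,3S)-3-[4-methoxy-3-(propan-2-yl)phenyl]-3-methyl-2-(prop-2-en-1-yl)cyclohexan-1-one
Product: 7 1-methoxy-2-(propan-2-yl)-4-[(1S,2S)-1,3,3-trimethyl-2-(prop-2-en-1-yl)cyclohexyl]benzene
Conditions: Me2Zn, TiCl4, CH2Cl2, −30 °C to rt
Reagents that add atoms: dimethylzinc (C[Zn]C)
Why: Reetz geminal dimethylation: dimethyltitanium dichloride, formed in the flask from Me2Zn and TiCl4, methylates the carbonyl group, the tertiary titanium alkoxide ionises and a second methyl group is delivered within the ion pair, turning C4=O into CMe2 while the terminal alkene and the aryl ether should be inert; no stereocentre is created and C5 and C10 are carried through.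

Step 3
Reactants: 7 1-methoxy-2-(propan-2-yl)-4-[(1S,2S)-1,3,3-trimethyl-2-(prop-2-en-1-yl)cyclohexyl]benzene
Product: 8 2-[(1S,2S)-2-[4-methoxy-3-(propan-2-yl)phenyl]-2,6,6-trimethylcyclohexyl]ethan-1-ol
Conditions: O3, CH2Cl2/MeOH, −78 °C; then NaBH4, −78 °C to rt
Reagents that add atoms: ozone ([O-][O+]=O)
Why: Ozonolysis of the terminal alkene with reductive work-up removes the terminal carbon and gives the primary alcohol at C7, the alkene reacting much faster than the anisole ring at −78 °C; no stereocentre is touched.

Step 4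
Reactants: 8 2-[(1S,2S)-2-[4-methoxy-3-(propan-2-yl)phenyl]-2,6,6-trimethylcyclohexyl]ethan-1-ol
Product: 11 12-methoxyabieta-8,11,13-triene (ferruginol methyl ether; 5S,10S), via triflate 9 (not isolated), via spiro cation 10 (not isolated)
Conditions: Tf2O, 2,6-di-tert-butyl-4-methylpyridine, CH2Cl2, −78 °C; then (CF3)2CHOH, −40 °C to rt
Reagents that add atoms: none
Why: O-Triflation gives primary triflate 9, which ionises with participation of the anisole ring: C8, the ring-C carbon para to the methoxy group and already bonded to C10, attacks C7 in a 5-exo-tet closure to give spiro cation 10, whose five-membered ring (C5, C6, C7, C8, C10) is the direct precursor of ring B. A Wagner–Meerwein 1,2-shift of C10 from C8 to the cationic neighbour C9 then expands this ring to the six-membered ring B, and loss of the C9 proton restores aromatic ring C with the methoxy group in place. The closest known reaction types are the aryl-assisted (Ar1-5) cyclialkylation of 4-(4-methoxyphenyl)butyl sulfonates through spiro arenium ions and the dienone–phenol ring expansion of spiro-fused cyclohexadienones. No stereocentre is created: C5 is untouched and C10 migrates with retention, so the trans A/B fusion follows from the trans aryl/side-chain relation fixed in step 1, while the spiro centre of 10 is transient. The step needs ipso rather than ortho attack, which the para methoxy group secures because both ortho carbons are meta to it, and it needs migration of C10 rather than C7 and towards C9 rather than C14, which the tertiary nature of C10 and the isopropyl group next to C14 secure. Since the aryl group enters the step bonded to C10 through C8 and leaves it bonded through C9, ring B cannot form by direct closure but only through this ring expansion.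

Step 5
Reactants: 11 12-methoxyabieta-8,11,13-triene
Product: 12 12-methoxyabieta-6,8,11,13-tetraene (5S,10S)
Conditions: DDQ, 1,4-dioxane, rt
Reagents that add atoms: none
Why: DDQ dehydrogenation: hydride abstraction from C7, the benzylic position para to the methoxy group, gives a stabilised cation that loses H6 to form the conjugated C6=C7 alkene, and the quaternary C10 blocks further aromatisation; no stereocentre is created.

Step 6
Reactants: 12 12-methoxyabieta-6,8,11,13-tetraene
Product: 13 6α,7α-epoxy-12-methoxyabieta-8,11,13-triene (5S,6R,7S,10S)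
Conditions: dimethyldioxirane, acetone, −20 °C; used crude
Reagents that add atoms: dimethyldioxirane (CC1(C)OO1)
Why: Epoxidation with neutral dimethyldioxirane should take place on the α face of the C6=C7 alkene, opposite the axial methyl groups on C10 and C4, which sets C6 (R) and C7 (S), and the acid-free medium should keep the labile p-methoxystyrene oxide intact.

Step 7
Reactants: 13 6α,7α-epoxy-12-methoxyabieta-8,11,13-triene (two molecules)
Product: 14 target dimer of two (5S,6R,7R,10S)-12-methoxyabieta-8,11,13-triene units joined through a 1,4-dioxane by the ether bonds C6α–O–C7'β and C7β–O–C6'α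
Conditions: Sc(OTf)3 (cat.), 4 Å molecular sieves, CH2Cl2 (1 M), −40 °C
Reagents that add atoms: none
Why: Lewis-acid-catalysed head-to-tail dimerisation of an epoxide to a 1,4-dioxane: each epoxide ionises at C7 to a p-methoxybenzylic cation that is captured on its β face, trans to the C6 oxygen, by the epoxide oxygen of the second molecule, and the same event at the second C7 closes the ring, so both C7 centres are inverted to the trans 7β ethers while each oxygen stays on its own C6 in the α configuration.

Compound list
1 | 3-methylcyclohex-2-en-1-one | CC1=CC(=O)CCC1 | starting material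
2 | 4-bromo-1-methoxy-2-(propan-2-yl)benzene (4-bromo-2-isopropylanisole) | COc1ccc(Br)cc1C(C)C | starting material
3 | [4-methoxy-3-(propan-2-yl)phenyl]lithium | [Li]c1ccc(OC)c(C(C)C)c1 | intermediate (not isolated)
4 | [4-methoxy-3-(propan-2-yl)phenyl]dimethylalane | C[Al](C)c1ccc(OC)c(C(C)C)c1 | intermediate (not isolated)
5 | dimethylaluminium (3S)-3-[4-methoxy-3-(propan-2-yl)phenyl]-3-methylcyclohex-1-en-1-olate | C[Al](C)OC1=C[C@@](C)(c2ccc(OC)c(C(C)C)c2)CCC1 | intermediate (not isolated)
6 | (2R,3S)-3-[4-methoxy-3-(propan-2-yl)phenyl]-3-methyl-2-(prop-2-en-1-yl)cyclohexan-1-one | C=CC[C@H]1C(=O)CCC[C@]1(C)c1ccc(OC)c(C(C)C)c1 | intermediate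
7 | 1-methoxy-2-(propan-2-yl)-4-[(1S,2S)-1,3,3-trimethyl-2-(prop-2-en-1-yl)cyclohexyl]benzene | C=CC[C@H]1C(C)(C)CCC[C@]1(C)c1ccc(OC)c(C(C)C)c1 | intermediate
8 | 2-[(1S,2S)-2-[4-methoxy-3-(propan-2-yl)phenyl]-2,6,6-trimethylcyclohexyl]ethan-1-ol | OCC[C@H]1C(C)(C)CCC[C@]1(C)c1ccc(OC)c(C(C)C)c1 | intermediate
9 | 2-[(1S,2S)-2-[4-methoxy-3-(propan-2-yl)phenyl]-2,6,6-trimethylcyclohexyl]ethyl trifluoromethanesulfonate | FC(F)(F)S(=O)(=O)OCC[C@H]1C(C)(C)CCC[C@]1(C)c1ccc(OC)c(C(C)C)c1 | intermediate (not isolated)
10 | spiro arenium triflate: 4-methoxy-3-(propan-2-yl)cyclohexadienyl cation whose sp3 carbon C8 is the spiro atom of the five-membered ring C5–C6–C7–C8–C10 of a trans-fused 4,4,10-trimethylhydrindane (5S,10S; spiro centre either configuration) | C[O+]=C1C=CC2(CC[C@H]3C(C)(C)CCC[C@]23C)C=C1C(C)C.[O-]S(=O)(=O)C(F)(F)F | intermediate (not isolated)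
11 | 12-methoxyabieta-8,11,13-triene, (4bS,8aS)-3-methoxy-4b,8,8-trimethyl-2-(propan-2-yl)-4b,5,6,7,8,8a,9,10-octahydrophenanthrene | COc1cc2c(cc1C(C)C)CC[C@H]1C(C)(C)CCC[C@]21C | intermediate
12 | 12-methoxyabieta-6,8,11,13-tetraene (5S,10S) | COc1cc2c(cc1C(C)C)C=C[C@H]1C(C)(C)CCC[C@]21C | intermediate
13 | 6α,7α-epoxy-12-methoxyabieta-8,11,13-triene (5S,6R,7S,10S) | COc1cc2c(cc1C(C)C)[C@@H]1O[C@@H]1[C@H]1C(C)(C)CCC[C@]21C | intermediate
14 | C2-symmetric dimer of 12-methoxyabieta-8,11,13-triene (each half 5S,6R,7R,10S) with a 1,4-dioxane ring formed by C6α–O–C7'β and C7β–O–C6'α | COc1cc2c(cc1C(C)C)[C@H]1O[C@H]3[C@H](O[C@@H]1[C@H]1C(C)(C)CCC[C@]21C)c1cc(C(C)C)c(OC)cc1[C@@]1(C)CCCC(C)(C)[C@H]31 | target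

Total step count: 7. Longest linear sequence: 7 steps (1 and 2 to 14).

Steps most likely to fail

Step 7. After ionisation at C7 the cation may undergo a 1,2-hydride shift from C6 (Meinwald rearrangement to the 6-ketone), or grow into oligoethers, faster than it is captured by a second epoxide. The fallback sets out from 13. Opening with methanol under pyridinium p-toluenesulfonate catalysis at 0 °C should give 7β,12-dimethoxyabieta-8,11,13-trien-6α-ol F1; its C7 configuration does not matter. F1 is then equilibrated with catalytic camphorsulfonic acid in toluene over 5 Å molecular sieves, which take up methanol. Reversible ether exchange at the p-methoxybenzylic C7 lets the 6α-hydroxyl group of one molecule replace the methoxy group of the other, twice, and the sequence comes back to the route at 14.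

Step 4. Attack by an ortho carbon instead of the ipso carbon would leave C10 on C8 and give the regioisomeric tricycle, and elimination or solvent capture of the triflate may compete with aryl participation. The fallback sets out from 8 and separates spirocyclisation from ring expansion. BBr3 (CH2Cl2, −78 to 0 °C) should give 4-[(1S,2S)-2-(2-hydroxyethyl)-1,3,3-trimethylcyclohexyl]-2-(propan-2-yl)phenol F2. I2, PPh3 and imidazole convert only the aliphatic hydroxyl group, giving 4-[(1S,2S)-2-(2-iodoethyl)-1,3,3-trimethylcyclohexyl]-2-(propan-2-yl)phenol F3. t-BuOK in t-BuOH/THF at high dilution alkylates the phenoxide at its para carbon, the only nucleophilic ring carbon within reach, to the isolable spiro[4.5]deca-6,9-dien-8-one F4, in which the cyclohexadienone is spiro-fused at C8 to the trans-hydrindane. Trifluoroacetic acid in CH2Cl2 then effects the dienone–phenol rearrangement, with the same shift of C10 from C8 to C9, to ferruginol F5. MeI and K2CO3 in acetone come back to the route at 11.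

Step 2. A 1,2-hydride shift from C5 to the tertiary C4 cation, or loss of a proton, may outrun methyl transfer and erode the C5 configuration. The fallback sets out from enolate 5, generated as in step 1, and avoids a cation at C4. Alkylation with tert-butyl bromoacetate should give tert-butyl 2-[(1R,2S)-2-[4-methoxy-3-(propan-2-yl)phenyl]-2-methyl-6-oxocyclohexyl]acetate F6. Takai–Lombardo methylenation (Zn, CH2Br2, TiCl4) gives the exocyclic alkene tert-butyl 2-[(1S,2S)-2-[4-methoxy-3-(propan-2-yl)phenyl]-2-methyl-6-methylidenecyclohexyl]acetate F7. Simmons–Smith cyclopropanation (Et2Zn, CH2I2) gives tert-butyl 2-[(4S,5S)-5-[4-methoxy-3-(propan-2-yl)phenyl]-5-methylspiro[2.5]octan-4-yl]acetate F8. Hydrogenolysis of the cyclopropane (H2, PtO2, AcOH) gives tert-butyl 2-[(1S,2S)-2-[4-methoxy-3-(propan-2-yl)phenyl]-2,6,6-trimethylcyclohexyl]acetate F9. LiAlH4 reduction comes back to the route at 8, so that 6 and 7 are bypassed.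

Further compounds
F1 | step 7 | 7β,12-dimethoxyabieta-8,11,13-trien-6α-ol (5S,6R,7R,10S) | COc1cc2c(cc1C(C)C)[C@@H](OC)[C@H](O)[C@H]1C(C)(C)CCC[C@]21C
F2 | step 4 | 4-[(1S,2S)-2-(2-hydroxyethyl)-1,3,3-trimethylcyclohexyl]-2-(propan-2-yl)phenol | OCC[C@H]1C(C)(C)CCC[C@]1(C)c1ccc(O)c(C(C)C)c1
F3 | step 4 | 4-[(1S,2S)-2-(2-iodoethyl)-1,3,3-trimethylcyclohexyl]-2-(propan-2-yl)phenol | ICC[C@H]1C(C)(C)CCC[C@]1(C)c1ccc(O)c(C(C)C)c1
F4 | step 4 | spirodienone: 2-(propan-2-yl)cyclohexa-2,5-dien-1-one spiro-fused at C4 (abietane C8) to the five-membered ring C5–C6–C7–C8–C10 of the trans-fused 4,4,10-trimethylhydrindane (5S,10S; spiro centre either configuration) | O=C1C=CC2(CC[C@H]3C(C)(C)CCC[C@]23C)C=C1C(C)C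
F5 | step 4 | ferruginol, abieta-8,11,13-trien-12-ol (5S,10S) | Oc1cc2c(cc1C(C)C)CC[C@H]1C(C)(C)CCC[C@]21C
F6 | step 2 | tert-butyl 2-[(1R,2S)-2-[4-methoxy-3-(propan-2-yl)phenyl]-2-methyl-6-oxocyclohexyl]acetate | CC(C)(C)OC(=O)C[C@H]1C(=O)CCC[C@]1(C)c1ccc(OC)c(C(C)C)c1
F7 | step 2 | tert-butyl 2-[(1S,2S)-2-[4-methoxy-3-(propan-2-yl)phenyl]-2-methyl-6-methylidenecyclohexyl]acetate | CC(C)(C)OC(=O)C[C@H]1C(=C)CCC[C@]1(C)c1ccc(OC)c(C(C)C)c1
F8 | step 2 | tert-butyl 2-[(4S,5S)-5-[4-methoxy-3-(propan-2-yl)phenyl]-5-methylspiro[2.5]octan-4-yl]acetate | CC(C)(C)OC(=O)C[C@H]1C2(CC2)CCC[C@]1(C)c1ccc(OC)c(C(C)C)c1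
F9 | step 2 | tert-butyl 2-[(1S,2S)-2-[4-methoxy-3-(propan-2-yl)phenyl]-2,6,6-trimethylcyclohexyl]acetate | CC(C)(C)OC(=O)C[C@H]1C(C)(C)CCC[C@]1(C)c1ccc(OC)c(C(C)C)c1
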